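Everything rests on reading C15, the dihydrofuran sp2 carbon that carries both oxygenated methylenes (C16, the ring OCH2, and C17, the CH2OAc carbon; C1–C14 is the carbocycle, C2 its CH–O carbon), as an opened oxetane. A 3-alkylideneoxetane from oxetan-3-one is carried as a strained, symmetric mask; in the key step the C2 hydroxyl opens it (5-exo-tet), forming the O–C16 bond, closing the dihydrofuran and freeing C17–OH in one operation, with no alkene geometry to control. The precursor is an acyclic (2R)-bromo dienol on a farnesyl-derived chain (Shi epoxidation sets C7/C8, CBS reduction sets C2). B-alkyl Suzuki macrocyclisation (C14–C1) and acetylation finish the route.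

Key step: step 11

Remark on the chemistry: cembrane numbering is used for the target and for the C1–C14 chain of compounds 11–16 (target = 2R,7R,8R) and farnesane numbering for 1–4. (2E,6E)-Farnesyl acetate is assumed to be commercial (otherwise one acetylation of commercial (2E,6E)-farnesol).

Step 1
Reactants: 1 (2E,6E)-farnesyl acetate
Product: 2 (2E,6E,10E)-12-hydroxyfarnesyl acetate
Conditions: SeO2 (cat.), t-BuOOH, salicylic acid (cat.), CH2Cl2, 0 °C to rt
Reagents that add atoms: tert-butyl hydroperoxide, CC(C)(C)OO (terminal oxidant; its oxygen is passed on by the catalyst SeO2, O=[Se]=O)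
Why: Catalytic SeO2 allylic oxidation (ene reaction, then [2,3]-sigmatropic shift) should attack the most electron-rich terminal alkene at its E-methyl group, the allylic acetate deactivating the 2,3-alkene, and no stereocenter is formed.

Step 2
Reactants: 2 (2E,6E,10E)-12-hydroxyfarnesyl acetate
Product: 3 (2E,6E,10E)-12-oxofarnesyl acetate
Conditions: activated MnO2, CH2Cl2, rt
Reagents that add atoms: none
Why: MnO2 oxidation is selective for allylic alcohols and should give the (E)-enal without touching the acetate or the alkene geometry.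

Step 3
Reactants: 3 (2E,6E,10E)-12-oxofarnesyl acetate
Product: 4 (2E,6R,7R,10E)-6,7-epoxy-12-oxofarnesyl acetate
Conditions: D-fructose-derived Shi ketone (0.3 equiv), Oxone (2KHSO5·KHSO4·K2SO4), K2CO3, Bu4NHSO4 (cat.), MeCN/CH2(OMe)2/aq. Na2B4O7 buffer (pH about 10.5), 0 °C, stopped before full conversion
Reagents that add atoms: potassium peroxymonosulfate (active component of Oxone), [K+].[O-]S(=O)(=O)OO
Why: In this Shi asymmetric epoxidation the electrophilic chiral dioxirane should select the only electron-rich alkene (C6=C7; C10=C11 is conjugated to the aldehyde and C2=C3 is deactivated by the allylic acetate), and the D-fructose-derived ketone should deliver oxygen through the spiro transition state to give the (6R,7R)-epoxide that becomes C7/C8 of the target.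

Step 4
Reactants: 4 (2E,6R,7R,10E)-6,7-epoxy-12-oxofarnesyl acetate
Product: 5 (2E,10E)-(6R,7R)-6,7-epoxy-3,7,11-trimethyltrideca-2,10,12-trien-1-yl acetate
Conditions: Ph3PCH3Br, KN(SiMe3)2, THF, 0 °C; then 4, −78 to 0 °C
Reagents that add atoms: methyltriphenylphosphonium bromide, C[P+](c1ccccc1)(c1ccccc1)c1ccccc1.[Br-]
Why: Wittig methylenation of the enal installs C14 as a terminal diene, the low temperature keeping the ylide away from the acetate and the epoxide being inert to it.

Step 5
Reactants: 5 (2E,10E)-(6R,7R)-6,7-epoxy-3,7,11-trimethyltrideca-2,10,12-trien-1-yl acetate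
Product: 6 (2E,10E)-(6R,7R)-6,7-epoxy-3,7,11-trimethyltrideca-2,10,12-trien-1-ol
Conditions: K2CO3 (cat.), MeOH, 0 °C to rt
Reagents that add atoms: none
Why: Base-catalysed transesterification with methanol removes the acetate, and the trisubstituted epoxide is stable to methoxide under these conditions.

Step 6
Reactants: 6 (2E,10E)-(6R,7R)-6,7-epoxy-3,7,11-trimethyltrideca-2,10,12-trien-1-ol
Product: 7 (2E,10E)-(6R,7R)-6,7-epoxy-3,7,11-trimethyltrideca-2,10,12-trienal
Conditions: activated MnO2, CH2Cl2, rt
Reagents that add atoms: none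
Why: MnO2 oxidation of the primary allylic alcohol should give the (E)-enal whose carbonyl carbon becomes C2, leaving diene and epoxide untouched.

Step 7
Reactants: 8 oxetan-3-one
Product: 9 3-(dibromomethylene)oxetane
Conditions: CBr4, PPh3, CH2Cl2, 0 °C; then 8, 0 °C to rt
Reagents that add atoms: carbon tetrabromide, BrC(Br)(Br)Br
Why: In this Ramirez dibromo-olefination (first stage of the Corey–Fuchs sequence) the non-basic ylide Ph3P=CBr2 should add readily to the strained, electrophilic ketone, and the symmetric product has no alkene geometry.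

Step 8
Reactants: 9 3-(dibromomethylene)oxetane; 7 (2E,10E)-(6R,7R)-6,7-epoxy-3,7,11-trimethyltrideca-2,10,12-trienal
Product: 11 (3E,11E)-(7R,8R)-1-bromo-7,8-epoxy-4,8,12-trimethyl-1-(oxetan-3-ylidene)tetradeca-3,11,13-trien-2-ol as both C2 epimers, via bromo(oxetan-3-ylidene)methyllithium 10 (not isolated)
Conditions: 9, n-BuLi, THF/Et2O/pentane (4:1:1), −105 °C; then 7, −105 to −90 °C; aq. NH4Cl at −90 °C; crude product used directly
Reagents that add atoms: none
Why: Bromine–lithium exchange on the 1,1-dibromoalkene (both bromines equivalent) gives a 1-bromo-1-lithioalkene that persists at −105 °C and adds 1,2 to the enal to form the C1–C2 bond, the uncontrolled C2 stereocenter being erased in step 9.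

Step 9
Reactants: 11 (3E,11E)-(7R,8R)-1-bromo-7,8-epoxy-4,8,12-trimethyl-1-(oxetan-3-ylidene)tetradeca-3,11,13-trien-2-ol (C2 epimers)
Product: 12 (3E,11E)-(7R,8R)-1-bromo-7,8-epoxy-4,8,12-trimethyl-1-(oxetan-3-ylidene)tetradeca-3,11,13-trien-2-one
Conditions: Dess–Martin periodinane, NaHCO3, CH2Cl2, 0 °C to rt
Reagents that add atoms: none
Why: Dess–Martin oxidation of the doubly allylic alcohol under buffered conditions should give the cross-conjugated α-bromo dienone while sparing epoxide and oxetane.

Step 10
Reactants: 12 (3E,11E)-(7R,8R)-1-bromo-7,8-epoxy-4,8,12-trimethyl-1-(oxetan-3-ylidene)tetradeca-3,11,13-trien-2-one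
Product: 13 (2R,3E,7R,8R,11E)-1-bromo-7,8-epoxy-4,8,12-trimethyl-1-(oxetan-3-ylidene)tetradeca-3,11,13-trien-2-ol
Conditions: (S)-2-methyl-CBS-oxazaborolidine (0.5 equiv), catecholborane, toluene, −78 °C
Reagents that add atoms: none
Why: In this CBS reduction the α-bromo tetrasubstituted alkenyl group acts as the large substituent and the β,β-disubstituted alkenyl group as the small one, so the (S)-oxazaborolidine should deliver hydride under reagent control to give the (2R)-alcohol, and catecholborane at −78 °C does not hydroborate the diene.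

Step 11
Reactants: 13 (2R,3E,7R,8R,11E)-1-bromo-7,8-epoxy-4,8,12-trimethyl-1-(oxetan-3-ylidene)tetradeca-3,11,13-trien-2-ol
Product: 14 [(5R)-4-bromo-5-[(1E,5R,6R,9E)-5,6-epoxy-2,6,10-trimethyldodeca-1,9,11-trien-1-yl]-2,5-dihydrofuran-3-yl]methanol
Conditions: Co(salen)OTf (5 mol%; salen = N,N′-bis(3,5-di-tert-butylsalicylidene)-1,2-cyclohexanediaminate, trivalent cobalt, racemic ligand), MeCN, 23 °C
Reagents that add atoms: none
Why: The trivalent cobalt Lewis acid binds the oxetane oxygen, the C2 hydroxyl attacks the oxetane methylene that lies cis to it across C1=C15 in an SN2 substitution driven by release of the four-membered-ring strain, and proton transfer frees the other methylene as the C17 primary alcohol. The closest known reaction type is the cobalt–salen- or Brønsted-acid-catalysed intramolecular opening of 3-substituted oxetanes by tethered alcohols to give tetrahydrofurans. The 2,5-dihydrofuran closes in the 5-exo-tet mode, and the flat O–C2–C1=C15–C16 array holds the in-plane oxetane C16–O bond almost collinear with the incoming oxygen. No new stereocenter is formed: C2 is retained because its C–O bond is never broken, and C7/C8 are untouched. The step needs chemoselectivity for the oxetane over the trisubstituted C7–C8 epoxide and over ionisation of the allylic C2–OH, and site selectivity between the two oxetane methylenes. The first should follow from the higher Lewis basicity of the oxetane, the intramolecular allylic attack and the deactivating bromine on C1, and the second from geometry, since only the cis methylene can be reached and the two are identical until then.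

Step 12
Reactants: 14 [(5R)-4-bromo-5-[(1E,5R,6R,9E)-5,6-epoxy-2,6,10-trimethyldodeca-1,9,11-trien-1-yl]-2,5-dihydrofuran-3-yl]methanol
Product: 16 17-O-deacetyllobophynin B (the macrocyclic primary alcohol), via C14 9-BBN borane 15 (not isolated)
Conditions: 9-BBN (2.5 equiv), THF, 0 °C to rt; then slow addition to PdCl2(dppf) (cat.), AsPh3 (cat.), Cs2CO3, DMF/THF/H2O, 50 °C, high dilution
Reagents that add atoms: none
Why: In this B-alkyl Suzuki–Miyaura macrocyclisation 9-BBN should hydroborate only the monosubstituted alkene of the diene at its terminal carbon (C14), and intramolecular coupling with the vinyl bromide at C1 then forms the C14–C1 bond and the 14-membered ring without creating or touching a stereocenter.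

Step 13
Reactants: 16 17-O-deacetyllobophynin B
Product: 17 lobophynin B
Conditions: Ac2O, pyridine, DMAP (cat.), CH2Cl2, 0 °C to rt
Reagents that add atoms: acetic anhydride, CC(=O)OC(C)=O
Why: DMAP-catalysed acetylation of the only hydroxyl group, a primary allylic alcohol, should give the target.

Compound list
1 | (2E,6E)-farnesyl acetate | CC(C)=CCC/C(C)=C/CC/C(C)=C/COC(C)=O | starting material
2 | (2E,6E,10E)-12-hydroxyfarnesyl acetate | OC/C(C)=C/CC/C(C)=C/CC/C(C)=C/COC(C)=O | intermediate
3 | (2E,6E,10E)-12-oxofarnesyl acetate | O=C/C(C)=C/CC/C(C)=C/CC/C(C)=C/COC(C)=O | intermediate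
4 | (2E,6R,7R,10E)-6,7-epoxy-12-oxofarnesyl acetate | O=C/C(C)=C/CC[C@@]1(C)O[C@@H]1CC/C(C)=C/COC(C)=O | intermediate
5 | (2E,10E)-(6R,7R)-6,7-epoxy-3,7,11-trimethyltrideca-2,10,12-trien-1-yl acetate | C=C/C(C)=C/CC[C@@]1(C)O[C@@H]1CC/C(C)=C/COC(C)=O | intermediate
6 | (2E,10E)-(6R,7R)-6,7-epoxy-3,7,11-trimethyltrideca-2,10,12-trien-1-ol | C=C/C(C)=C/CC[C@@]1(C)O[C@@H]1CC/C(C)=C/CO | intermediate
7 | (2E,10E)-(6R,7R)-6,7-epoxy-3,7,11-trimethyltrideca-2,10,12-trienal | C=C/C(C)=C/CC[C@@]1(C)O[C@@H]1CC/C(C)=C/C=O | intermediate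
8 | oxetan-3-one | O=C1COC1 | starting material
9 | 3-(dibromomethylene)oxetane | BrC(Br)=C1COC1 | intermediate
10 | bromo(oxetan-3-ylidene)methyllithium | [Li]C(Br)=C1COC1 | intermediate
11 | (3E,11E)-(7R,8R)-1-bromo-7,8-epoxy-4,8,12-trimethyl-1-(oxetan-3-ylidene)tetradeca-3,11,13-trien-2-ol, both C2 epimers | C=C/C(C)=C/CC[C@@]1(C)O[C@@H]1CC/C(C)=C/C(O)C(Br)=C2COC2 | intermediate
12 | (3E,11E)-(7R,8R)-1-bromo-7,8-epoxy-4,8,12-trimethyl-1-(oxetan-3-ylidene)tetradeca-3,11,13-trien-2-one | C=C/C(C)=C/CC[C@@]1(C)O[C@@H]1CC/C(C)=C/C(=O)C(Br)=C2COC2 | intermediate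
13 | (2R,3E,7R,8R,11E)-1-bromo-7,8-epoxy-4,8,12-trimethyl-1-(oxetan-3-ylidene)tetradeca-3,11,13-trien-2-ol | C=C/C(C)=C/CC[C@@]1(C)O[C@@H]1CC/C(C)=C/[C@@H](O)C(Br)=C2COC2 | intermediate
14 | [(5R)-4-bromo-5-[(1E,5R,6R,9E)-5,6-epoxy-2,6,10-trimethyldodeca-1,9,11-trien-1-yl]-2,5-dihydrofuran-3-yl]methanol | C=C/C(C)=C/CC[C@@]1(C)O[C@@H]1CC/C(C)=C/[C@H]2OCC(CO)=C2Br | intermediate
15 | C14 B-alkyl-9-BBN borane of 14, its hydroxyl held as the 9-BBN borinate | C(B1C2CCCC1CCC2)C/C(C)=C/CC[C@@]3(C)O[C@@H]3CC/C(C)=C/[C@H]4OCC(COB5C6CCCC5CCC6)=C4Br | intermediate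
16 | 17-O-deacetyllobophynin B | OCC1=C2CC/C(C)=C/CC[C@@]3(C)O[C@@H]3CC/C(C)=C/[C@H]2OC1 | intermediate
17 | lobophynin B | CC(=O)OCC1=C2CC/C(C)=C/CC[C@@]3(C)O[C@@H]3CC/C(C)=C/[C@H]2OC1 | target

Total step count: 13. Longest linear sequence: 12 steps (steps 1–6 and 8–13, from farnesyl acetate).

Steps most likely to fail

Step 12 (macrocyclisation): oligomerisation, β-hydride elimination of the alkylpalladium intermediate or slow oxidative addition at the hindered vinyl bromide may outrun ring closure. The fallback closes the ring at C1–C2 instead of C14–C1 and sets out from 6. Hydroboration with 9-BBN and intermolecular B-alkyl Suzuki coupling with an excess of dibromide 9 (PdCl2(dppf), K3PO4, DMF/THF/H2O) should give the mono-coupled vinyl bromide alcohol F1, and MnO2 then gives the enal F2. Nozaki–Hiyama–Kishi macrocyclisation (CrCl2, NiCl2 cat., DMSO/THF, high dilution) should give the macrocyclic dienol F3 as C2 epimers. Dess–Martin oxidation gives the macrocyclic dienone F4, and CBS reduction with the (S)-oxazaborolidine should give the (2R)-dienol F5. The cobalt–salen oxetane opening of step 11, applied to F5, comes back to the route at 16.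

Step 11 (key step): Lewis-acid opening of the C7–C8 epoxide, ionisation of the allylic C2–O bond or slow turnover at the oxetane may compete. The fallback replaces electrophile activation by an acid-free anionic closure and sets out from 13. KN(SiMe3)2 with 18-crown-6 in THF (0 to 40 °C) should form the potassium alkoxide F6, which opens the cis oxetane methylene by intramolecular SN2 attack to give the primary alkoxide F7. Quenching with aq. NH4Cl returns to the route at 14.

Step 10 (CBS reduction): facial discrimination may be poor because both substituents of the ketone are alkenyl groups. The fallback is a Sharpless kinetic resolution in place of oxidation and reduction and sets out from 11 (C2 epimers). Ti(OiPr)4, D-(−)-diisopropyl tartrate, t-BuOOH and 4 Å sieves in CH2Cl2 at −20 °C should epoxidise the C3=C4 alkene of the (2S)-epimer to the diepoxy alcohol F8. The slow-reacting (2R)-epimer is recovered; it is 13, where the fallback rejoins the route, so that steps 9 and 10 are not needed.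

Further compounds
F1 | step 12 | (2E,10E)-(6R,7R)-14-bromo-6,7-epoxy-3,7,11-trimethyl-14-(oxetan-3-ylidene)tetradeca-2,10-dien-1-ol | BrC(=C1COC1)CC/C(C)=C/CC[C@@]2(C)O[C@@H]2CC/C(C)=C/CO
F2 | step 12 | (2E,10E)-(6R,7R)-14-bromo-6,7-epoxy-3,7,11-trimethyl-14-(oxetan-3-ylidene)tetradeca-2,10-dienal | BrC(=C1COC1)CC/C(C)=C/CC[C@@]2(C)O[C@@H]2CC/C(C)=C/C=O
F3 | step 12 | (3E,11E)-(7R,8R)-7,8-epoxy-4,8,12-trimethyl-1-(oxetan-3-ylidene)cyclotetradeca-3,11-dien-2-ol, both C2 epimers (cembrane numbering) | OC1C(=C2COC2)CC/C(C)=C/CC[C@@]3(C)O[C@@H]3CC/C(C)=C/1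
F4 | step 12 | (3E,11E)-(7R,8R)-7,8-epoxy-4,8,12-trimethyl-1-(oxetan-3-ylidene)cyclotetradeca-3,11-dien-2-one (cembrane numbering) | O=C1C(=C2COC2)CC/C(C)=C/CC[C@@]3(C)O[C@@H]3CC/C(C)=C/1
F5 | step 12 | (2R,3E,7R,8R,11E)-7,8-epoxy-4,8,12-trimethyl-1-(oxetan-3-ylidene)cyclotetradeca-3,11-dien-2-ol (cembrane numbering) | O[C@H]1C(=C2COC2)CC/C(C)=C/CC[C@@]3(C)O[C@@H]3CC/C(C)=C/1
F6 | step 11 | potassium C2 alkoxide of 13 | C=C/C(C)=C/CC[C@@]1(C)O[C@@H]1CC/C(C)=C/[C@@H]([O-])C(Br)=C2COC2.[K+]
F7 | step 11 | potassium C17 alkoxide of 14 | C=C/C(C)=C/CC[C@@]1(C)O[C@@H]1CC/C(C)=C/[C@H]2OCC(C[O-])=C2Br.[K+]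
F8 | step 10 | (2S,3R,4R,7R,8R,11E)-1-bromo-3,4:7,8-diepoxy-4,8,12-trimethyl-1-(oxetan-3-ylidene)tetradeca-11,13-dien-2-ol | C=C/C(C)=C/CC[C@@]1(C)O[C@@H]1CC[C@@]2(C)O[C@@H]2[C@H](O)C(Br)=C3COC3
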